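**Retrosynthetic overview**
1. Only the pyranone C-ring is built; it is formed last by Baker–Venkataraman rearrangement and cyclodehydration, which splits the target into A-ring ketone 7 and B-ring acid 15 (both aromatic rings are bought).
2. Ketone 7 comes from 2-methoxyresorcinol: C–H borylation/oxidation installs the ring-closing oxygen, and directed ortho-metalation installs the methoxyacetyl group, so the 6-OMe (not 8-OMe) pattern is fixed by construction.
3. Acid 15 comes from methyl 3,5-dibromo-4-hydroxybenzoate by two sequential Br/Mg exchange–prenylations (this desymmetrises the ring).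
4. The (E)-4-hydroxy-3-methylbut-2-enyl chain is made by SeO2 oxidation of the first prenyl group before the second prenyl is introduced.
5. MOM and TBS groups are removed in the final acidic operation.

Assumption: the target has no stereocentres (it is achiral), so "single enantiomer" reduces to controlling the (E)-olefin; N,2-dimethoxy-N-methylacetamide (5) is taken as a catalogue reagent.

**A-ring fragment**

Step 1
Reactants: 1, 2-methoxybenzene-1,3-diol (2-methoxyresorcinol)
Product: 2, 2-methoxy-1,3-bis(methoxymethoxy)benzene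
Conditions: MOMCl (2.5 equiv), i-Pr2NEt, CH2Cl2, 0 °C → rt
Reagents that add atoms: chloromethyl methyl ether (MOMCl), COCCl
Why: Williamson-type O-alkylation of both phenols gives the bis-MOM ether, which later serves as the ortho-directing group.

Step 2
Reactants: 2
Product: 3, 4-methoxy-3,5-bis(methoxymethoxy)phenol
Conditions: [Ir(OMe)(cod)]2 (1.5 mol %), dtbpy (3 mol %), B2pin2, THF, 80 °C; then 30% H2O2, aq NaOH, 0 °C → rt (one pot)
Reagents that add atoms: hydrogen peroxide, OO (phenol oxygen; B2pin2 leaves no atoms in the product)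
Why: Sterically controlled Ir-catalysed C–H borylation occurs only at C-5, the sole C–H with no ortho substituent, and the aryl boronate is oxidised in situ to the phenol.

Step 3
Reactants: 3
Product: 4, 5-(benzyloxy)-2-methoxy-1,3-bis(methoxymethoxy)benzene
Conditions: BnBr, K2CO3, DMF, rt
Reagents that add atoms: benzyl bromide, BrCc1ccccc1
Why: Williamson etherification gives the future ring-closing oxygen a protecting group orthogonal to MOM.

Step 4
Reactants: 4; 5, N,2-dimethoxy-N-methylacetamide (Weinreb amide of methoxyacetic acid)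
Product: 6, 1-[6-(benzyloxy)-3-methoxy-2,4-bis(methoxymethoxy)phenyl]-2-methoxyethan-1-one
Conditions: n-BuLi (1.1 equiv), THF, 0 °C, 1 h; then 5, −78 → 0 °C
Reagents that add atoms: none beyond reactant 5
Why: Directed ortho-metalation occurs at the only ring C–H (between OMOM and OBn; the two are equivalent), and Weinreb acylation stops cleanly at the ketone.

Step 5
Reactants: 6
Product: 7, 1-[6-hydroxy-3-methoxy-2,4-bis(methoxymethoxy)phenyl]-2-methoxyethan-1-one
Conditions: H2 (1 atm), 10% Pd/C, EtOAc, rt
Reagents that add atoms: none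
Why: Hydrogenolysis removes only the benzyl ether (no alkenes are present yet), freeing the one ortho-OH that will become O-1 of the flavone.

**B-ring fragment**

Step 6
Reactants: 8, methyl 3,5-dibromo-4-hydroxybenzoate
Product: 9, methyl 3,5-dibromo-4-(methoxymethoxy)benzoate
Conditions: MOMCl, i-Pr2NEt, CH2Cl2, 0 °C → rt
Reagents that add atoms: chloromethyl methyl ether, COCCl
Why: The acidic 2,6-dibromophenol is O-alkylated easily, and the MOM group then assists the ortho Br/Mg exchanges by chelation.

Step 7
Reactants: 9; 10, 1-bromo-3-methylbut-2-ene (prenyl bromide)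
Product: 11, methyl 3-bromo-4-(methoxymethoxy)-5-(3-methylbut-2-en-1-yl)benzoate
Conditions: i-PrMgCl·LiCl (1.05 equiv), THF, −40 °C, 1 h; then CuBr·SMe2 (10 mol %), 10, −40 → 0 °C
Reagents that add atoms: none beyond reactant 10
Why: Knochel Br/Mg exchange of the doubly activated dibromide stops after one exchange and tolerates the ester at low temperature; Cu-catalysed allylic substitution in THF gives the linear (SN2) prenyl arene.

Step 8
Reactants: 11
Product: 12, methyl 3-bromo-5-[(2E)-4-hydroxy-3-methylbut-2-en-1-yl]-4-(methoxymethoxy)benzoate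
Conditions: SeO2 (0.5 equiv), t-BuOOH (3 equiv), salicylic acid (10 mol %), CH2Cl2, rt; then NaBH4, CeCl3·7H2O, MeOH, 0 °C (returns any over-oxidised enal to the alcohol)
Reagents that add atoms: tert-butyl hydroperoxide, CC(C)(C)OO (oxygen delivered via SeO2, O=[Se]=O)
Why: Riley/Sharpless allylic oxidation proceeds by an ene reaction and [2,3]-shift at the methyl group trans to the chain on the more substituted olefin carbon, which sets the (E)-olefin; the ArCH2 position is not attacked.

Step 9
Reactants: 12
Product: 13, methyl 3-bromo-5-[(2E)-4-{[tert-butyl(dimethyl)silyl]oxy}-3-methylbut-2-en-1-yl]-4-(methoxymethoxy)benzoate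
Conditions: TBSCl, imidazole, DMF, rt
Reagents that add atoms: tert-butyldimethylsilyl chloride, CC(C)(C)[Si](C)(C)Cl
Why: Silylation masks the primary alcohol for the Grignard, esterification and enolate steps; the olefin geometry is untouched.

Step 10
Reactants: 13; 10, prenyl bromide
Product: 14, methyl 3-[(2E)-4-{[tert-butyl(dimethyl)silyl]oxy}-3-methylbut-2-en-1-yl]-4-(methoxymethoxy)-5-(3-methylbut-2-en-1-yl)benzoate
Conditions: i-PrMgCl·LiCl (1.1 equiv), THF, −20 → −5 °C; then CuBr·SMe2 (10 mol %), 10, → 0 °C
Reagents that add atoms: none beyond reactant 10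
Why: A second chelation-assisted Br/Mg exchange (ortho-OMOM, para-ester) and Cu-catalysed SN2 prenylation install the unoxidised prenyl group; the silyl ether, ester and (E)-olefin are inert.

Step 11
Reactants: 14
Product: 15, 3-[(2E)-4-{[tert-butyl(dimethyl)silyl]oxy}-3-methylbut-2-en-1-yl]-4-(methoxymethoxy)-5-(3-methylbut-2-en-1-yl)benzoic acid
Conditions: LiOH·H2O, THF/MeOH/H2O, 40 °C; acidify to pH 4–5 with citric acid
Reagents that add atoms: lithium hydroxide/water, [Li+].[OH-] (oxygen of the acid OH)
Why: Saponification of the methyl ester; the alkyl TBS ether and aryl MOM ether are base-stable, and the mild acidification preserves both.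

**Fragment union and endgame**

Step 12
Reactants: 7; 15
Product: 16, 4-methoxy-2-(methoxyacetyl)-3,5-bis(methoxymethoxy)phenyl 3-[(2E)-4-{[tert-butyl(dimethyl)silyl]oxy}-3-methylbut-2-en-1-yl]-4-(methoxymethoxy)-5-(3-methylbut-2-en-1-yl)benzoate
Conditions: EDCI·HCl, DMAP, CH2Cl2, rt
Reagents that add atoms: none
Why: Steglich esterification acylates the only free OH in 7 under neutral conditions that tolerate MOM, TBS and the prenyl groups.

Step 13
Reactants: 16
Product: 17, 1-[6-hydroxy-3-methoxy-2,4-bis(methoxymethoxy)phenyl]-2-methoxy-3-{3-[(2E)-4-{[tert-butyl(dimethyl)silyl]oxy}-3-methylbut-2-en-1-yl]-4-(methoxymethoxy)-5-(3-methylbut-2-en-1-yl)phenyl}propane-1,3-dione (C-2 is enolisable; obtained as a keto/enol/hemiketal mixture)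
Conditions: LiHMDS (3 equiv), THF, −78 → −10 °C; AcOH quench
Reagents that add atoms: none
Why: Baker–Venkataraman rearrangement: the α-methoxy ketone enolate attacks the neighbouring aryl ester (intramolecular O→C acyl transfer) to give the 2-methoxy-1,3-diketone.

Step 14
Reactants: 17
Product: 18, dodoviscin G, 5,7-dihydroxy-2-{4-hydroxy-3-[(2E)-4-hydroxy-3-methylbut-2-en-1-yl]-5-(3-methylbut-2-en-1-yl)phenyl}-3,6-dimethoxy-4H-chromen-4-one
Conditions: (i) CSA (0.2 equiv), 4 Å MS, CH2Cl2, rt (ring closure with MOM groups still on); (ii) add MeOH and 3 M aq HCl, 40 °C, 3–6 h (one pot)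
Reagents that add atoms: none
Why: Acid-catalysed cyclodehydration through the only free ortho-OH gives the 3-methoxyflavone with 6-OMe regiochemistry before the much slower MOM and TBS solvolysis unveils the four hydroxyls; no stereocentre is formed and the (E)-olefin is not involved.

**Compound list**
1 | 2-methoxybenzene-1,3-diol | COc1c(O)cccc1O | starting material
2 | 2-methoxy-1,3-bis(methoxymethoxy)benzene | COCOc1cccc(OCOC)c1OC | intermediate
3 | 4-methoxy-3,5-bis(methoxymethoxy)phenol | COCOc1cc(O)cc(OCOC)c1OC | intermediate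
4 | 5-(benzyloxy)-2-methoxy-1,3-bis(methoxymethoxy)benzene | COCOc1cc(OCc2ccccc2)cc(OCOC)c1OC | intermediate
5 | N,2-dimethoxy-N-methylacetamide | COCC(=O)N(C)OC | starting material
6 | 1-[6-(benzyloxy)-3-methoxy-2,4-bis(methoxymethoxy)phenyl]-2-methoxyethan-1-one | COCC(=O)c1c(OCc2ccccc2)cc(OCOC)c(OC)c1OCOC | intermediate
7 | 1-[6-hydroxy-3-methoxy-2,4-bis(methoxymethoxy)phenyl]-2-methoxyethan-1-one | COCC(=O)c1c(O)cc(OCOC)c(OC)c1OCOC | intermediate
8 | methyl 3,5-dibromo-4-hydroxybenzoate | COC(=O)c1cc(Br)c(O)c(Br)c1 | starting material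
9 | methyl 3,5-dibromo-4-(methoxymethoxy)benzoate | COCOc1c(Br)cc(cc1Br)C(=O)OC | intermediate
10 | 1-bromo-3-methylbut-2-ene (prenyl bromide) | CC(C)=CCBr | starting material
11 | methyl 3-bromo-4-(methoxymethoxy)-5-(3-methylbut-2-en-1-yl)benzoate | COCOc1c(Br)cc(cc1CC=C(C)C)C(=O)OC | intermediate
12 | methyl 3-bromo-5-[(2E)-4-hydroxy-3-methylbut-2-en-1-yl]-4-(methoxymethoxy)benzoate | COCOc1c(Br)cc(cc1C/C=C(\C)CO)C(=O)OC | intermediate
13 | TBS ether of 12 | COCOc1c(Br)cc(cc1C/C=C(\C)CO[Si](C)(C)C(C)(C)C)C(=O)OC | intermediate
14 | methyl 3-[(2E)-4-(TBSO)-3-methylbut-2-en-1-yl]-4-(methoxymethoxy)-5-(3-methylbut-2-en-1-yl)benzoate | COCOc1c(CC=C(C)C)cc(cc1C/C=C(\C)CO[Si](C)(C)C(C)(C)C)C(=O)OC | intermediate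
15 | corresponding benzoic acid | COCOc1c(CC=C(C)C)cc(cc1C/C=C(\C)CO[Si](C)(C)C(C)(C)C)C(=O)O | intermediate
16 | aryl ester of 7 with 15 | COCC(=O)c1c(OC(=O)c2cc(CC=C(C)C)c(OCOC)c(C/C=C(\C)CO[Si](C)(C)C(C)(C)C)c2)cc(OCOC)c(OC)c1OCOC | intermediate
17 | 2-methoxy-1,3-diketone | COC(C(=O)c1c(O)cc(OCOC)c(OC)c1OCOC)C(=O)c1cc(CC=C(C)C)c(OCOC)c(C/C=C(\C)CO[Si](C)(C)C(C)(C)C)c1 | intermediate
18 | dodoviscin G | COc1c(O)cc2oc(-c3cc(CC=C(C)C)c(O)c(C/C=C(\C)CO)c3)c(OC)c(=O)c2c1O | target

**Totals**
Total steps: 14. Longest linear sequence: 9 steps (8 → 18, steps 6–14); the A-ring branch is 5 steps before the union.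

**Three steps most likely to fail, with fallbacks**
1. Step 14 (acidic ring closure and global deprotection). The risks are loss of the ortho MOM before ring closure (which would give the 8-OMe isomer), chroman formation from the ortho-prenyl phenol, and solvolysis of the allylic alcohol. Fallback: close the ring under base by the chalcone/Algar–Flynn–Oyamada route. This uses the acetophenone analogue of 7 and the aldehyde derived from 14, with H2O2/NaOH and then MeI for 3-OMe. MOM groups are then removed non-protically (TMSOTf/2,2′-bipyridyl, then TBAF).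
2. Steps 7 and 10 (Br/Mg exchange and Cu-catalysed prenylation next to a methyl ester). The risks are ester attack, SN2′ (reverse-prenyl) product, and a sluggish second exchange. Fallback: switch to Pd cross-coupling with tributyl(prenyl)stannane (Stille) or prenyl-Bpin (Suzuki) on methyl 3-bromo-4-hydroxy-5-iodobenzoate MOM ether, coupling at C–I first and C–Br second.
3. Step 8 (SeO2 allylic oxidation). The risks are modest conversion and over-oxidation. Fallback: build the oxygenated chain directly by trapping the aryl-Mg with allyl bromide, then E-selective cross-metathesis with methacrolein (Hoveyda–Grubbs II) and Luche reduction.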